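## Retrosynthetic overview

1. The target is reached from its C5 epimer mixture by kinetic protonation of the C5 enolate, which sets the last stereocentre.
2. The dihydrofuran ring is closed last, by intramolecular oxa-Michael addition–elimination of the side-chain hydroxyl onto the enolised 2-methoxy-1,3-dione.
3. The carbocycle is closed just before, by intramolecular aldol-type (Claisen/Dieckmann) addition of a hydrazone azaenolate to the carbonyl of an α-quaternary γ-butyrolactone; this opens the lactone.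
4. The α-quaternary lactone comes from a three-component union: α-methylene lactone + azaenolate of 1,3-dimethoxyacetone dimethylhydrazone (Michael addition) + allyl bromide.
5. The α-methylene lactone comes from (R)-5-methylfuran-2(5H)-one and an aryl Grignard reagent. Ring order: butenolide (template), then cyclohexanedione ring, then dihydrofuran ring.

Assumption: the SMILES is read as (2R,3S,3aR,5S), i.e. 2-methyl and 3a-allyl cis, 3-aryl trans to both, 5-methoxy cis to the allyl group.

## Route

Step 1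
Reactants: 1 (R)-but-3-yn-2-ol
Product: 3 (R)-4-hydroxypent-2-ynoic acid, via dilithium alkoxide acetylide 2 (not isolated)
Conditions: n-BuLi (2.1 equiv), THF, −78 → 0 °C; CO2 (g), −78 °C → rt; then 2 M HCl
Reagents that add atoms: carbon dioxide, O=C=O
Why: Double deprotonation gives the alkoxide–acetylide, whose carbon terminus is carboxylated by CO2 (acetylide carboxylation) without touching the carbinol stereocentre.

Step 2
Reactants: 3 (R)-4-hydroxypent-2-ynoic acid
Product: 5 (R)-5-methylfuran-2(5H)-one, via (R,Z)-4-hydroxypent-2-enoic acid 4 (not isolated)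
Conditions: H2 (1 atm), Pd/CaCO3 poisoned with Pb(OAc)2, quinoline, EtOAc, rt; then TsOH (cat.), CH2Cl2, rt
Reagents that add atoms: none
Why: Lindlar semihydrogenation (syn addition) gives the Z-alkene, which brings OH and CO2H together for acid-catalysed lactonisation; the stereocentre (future C2) is retained.

Step 3
Reactants: 6 5-bromo-1,2,3-trimethoxybenzene
Product: 7 (3,4,5-trimethoxyphenyl)magnesium bromide (titrated THF solution)
Conditions: Mg turnings, I2 (cat.), THF, 40 °C
Reagents that add atoms: magnesium, [Mg]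
Why: Grignard formation by insertion of magnesium into the aryl C–Br bond; the aryl methyl ethers are inert.

Step 4
Reactants: 5 (R)-5-methylfuran-2(5H)-one; 7 (3,4,5-trimethoxyphenyl)magnesium bromide
Product: 9 (3R,4R,5R)-3-[(dimethylamino)methyl]-5-methyl-4-(3,4,5-trimethoxyphenyl)oxolan-2-one, via bromomagnesium lactone enolate 8 (not isolated)
Conditions: CuBr·SMe2 (10 mol %), THF, −78 °C; then CH2=NMe2+ I− (2 equiv), −78 °C → rt; NaHCO3 (aq) work-up
Reagents that add atoms: N,N-dimethylmethyleneiminium iodide (Eschenmoser's salt), C=[N+](C)C.[I-]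
Why: Copper-catalysed 1,4-addition of the aryl Grignard reagent occurs anti to the C5 methyl group (sets the future C3, trans to methyl), and the enolate is trapped by the iminium salt in a Mannich reaction anti to the new aryl group.

Step 5
Reactants: 9 (3R,4R,5R)-3-[(dimethylamino)methyl]-5-methyl-4-(3,4,5-trimethoxyphenyl)oxolan-2-one
Product: 11 (4S,5R)-5-methyl-3-methylidene-4-(3,4,5-trimethoxyphenyl)oxolan-2-one, via trimethylammonium iodide 10 (not isolated)
Conditions: MeI, MeOH, rt; then NaHCO3 (aq), CH2Cl2, rt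
Reagents that add atoms: none
Why: N-methylation followed by mild-base Hofmann-type (E1cB) elimination of trimethylamine gives the exocyclic Michael acceptor; the weak base leaves the benzylic stereocentre alone.

Step 6
Reactants: 12 methyl 2-methoxyacetate (2 equiv)
Product: 13 methyl 2,4-dimethoxy-3-oxobutanoate (racemic)
Conditions: NaH (0.55 equiv), THF, 0 °C → reflux; then 1 M HCl
Reagents that add atoms: none
Why: Claisen self-condensation, driven by deprotonation of the β-keto ester product.

Step 7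
Reactants: 13 methyl 2,4-dimethoxy-3-oxobutanoate
Product: 14 1,3-dimethoxypropan-2-one
Conditions: 1 M H2SO4 (aq), reflux
Reagents that add atoms: none
Why: Acidic ester hydrolysis and decarboxylation of the β-keto acid (ketonic cleavage) leave the symmetrical ketone.

Step 8
Reactants: 14 1,3-dimethoxypropan-2-one
Product: 15 2-(1,3-dimethoxypropan-2-ylidene)-1,1-dimethylhydrazine
Conditions: Me2NNH2 (1.5 equiv), AcOH (cat.), EtOH, reflux
Reagents that add atoms: N,N-dimethylhydrazine, CN(C)N
Why: Hydrazone condensation masks the ketone so that its α-protons are less acidic than a lactone α-proton; the ketone is symmetrical, so there is no regiochemical issue.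

Step 9
Reactants: 15 2-(1,3-dimethoxypropan-2-ylidene)-1,1-dimethylhydrazine; 11 (4S,5R)-5-methyl-3-methylidene-4-(3,4,5-trimethoxyphenyl)oxolan-2-one
Product: 18 (3R,4S,5R)-3-[3-(2,2-dimethylhydrazinylidene)-2,4-dimethoxybutyl]-5-methyl-3-(prop-2-en-1-yl)-4-(3,4,5-trimethoxyphenyl)oxolan-2-one (both epimers at the side-chain CH(OMe)), via lithium hydrazone azaenolate 16 (not isolated), via lithium lactone enolate 17 (not isolated)
Conditions: LiN(iPr)2 (1.05 equiv), THF, 0 °C; then 11, −78 °C; then allyl bromide, DMPU, −78 → −20 °C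
Reagents that add atoms: allyl bromide, C=CCBr
Why: The Corey–Enders azaenolate adds to the methylene lactone in a Michael reaction, and the resulting lactone enolate, which the hydrazone cannot quench, is C-allylated (SN2) on the face opposite the neighbouring aryl group, fixing the quaternary centre (future C3a) with allyl trans to aryl.

Step 10
Reactants: 18 (3R,4S,5R)-3-[3-(2,2-dimethylhydrazinylidene)-2,4-dimethoxybutyl]-5-methyl-3-(prop-2-en-1-yl)-4-(3,4,5-trimethoxyphenyl)oxolan-2-one
Product: 21 (2R,3S,3aR)-5,7-dimethoxy-2-methyl-3a-(prop-2-en-1-yl)-3-(3,4,5-trimethoxyphenyl)-3,3a,4,5-tetrahydro-1-benzofuran-6(2H)-one (both C5 epimers), via hydroxy keto hydrazone 19 (not isolated), via hydroxy 1,3-dione 20 (not isolated)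
Conditions: LiN(iPr)2 (2.2 equiv), THF, −78 → 0 °C; then 2 M HCl, THF, 40 °C
Reagents that add atoms: water, O
Why: The kinetic azaenolate at the CH2OMe carbon closes the carbocycle by a 6-exo intramolecular aldol-type (Claisen/Dieckmann) addition to the lactone carbonyl with expulsion of the C2 alkoxide, and aqueous acid then hydrolyses the hydrazone and lets the freed alcohol close the dihydrofuran by intramolecular oxa-Michael addition to the enolised 2-methoxy-1,3-dione with loss of water, leaving C2, C3 and C3a untouched.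

Step 11
Reactants: 21 (2R,3S,3aR)-5,7-dimethoxy-2-methyl-3a-(prop-2-en-1-yl)-3-(3,4,5-trimethoxyphenyl)-3,3a,4,5-tetrahydro-1-benzofuran-6(2H)-one (both C5 epimers)
Product: 23 (2R,3S,3aR,5S)-5,7-dimethoxy-2-methyl-3a-(prop-2-en-1-yl)-3-(3,4,5-trimethoxyphenyl)-3,3a,4,5-tetrahydro-1-benzofuran-6(2H)-one, via lithium dienolate 22 (not isolated)
Conditions: LiN(iPr)2 (1.2 equiv), THF, −78 °C; then AcOH in THF, −78 °C; neutral work-up
Reagents that add atoms: none
Why: Stork–Danheiser-type α'-deprotonation (C5–H is the only acidic proton) followed by irreversible kinetic (Zimmerman) protonation from the face opposite the pseudo-axial angular allyl group puts H anti and OMe syn to allyl, i.e. 5S.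

## Compound list

1 | (R)-but-3-yn-2-ol | C#C[C@@H](C)O | starting material
2 | lithium (R)-4-lithiobut-3-yn-2-olate (not isolated) | [Li]C#C[C@@H](C)O[Li] | intermediate
3 | (R)-4-hydroxypent-2-ynoic acid | C[C@@H](O)C#CC(=O)O | intermediate
4 | (R,Z)-4-hydroxypent-2-enoic acid (not isolated) | C[C@@H](O)/C=C\C(=O)O | intermediate
5 | (R)-5-methylfuran-2(5H)-one | C[C@H]1OC(=O)C=C1 | intermediate
6 | 5-bromo-1,2,3-trimethoxybenzene | COc1cc(Br)cc(OC)c1OC | starting material
7 | (3,4,5-trimethoxyphenyl)magnesium bromide | COc1cc([Mg]Br)cc(OC)c1OC | intermediate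
8 | bromomagnesium enolate of (4R,5R)-5-methyl-4-(3,4,5-trimethoxyphenyl)oxolan-2-one (not isolated) | C[C@H]1OC(O[Mg]Br)=C[C@@H]1c1cc(OC)c(OC)c(OC)c1 | intermediate
9 | (3R,4R,5R)-3-[(dimethylamino)methyl]-5-methyl-4-(3,4,5-trimethoxyphenyl)oxolan-2-one | CN(C)C[C@@H]1C(=O)O[C@H](C)[C@H]1c1cc(OC)c(OC)c(OC)c1 | intermediate
10 | [(3R,4R,5R)-5-methyl-2-oxo-4-(3,4,5-trimethoxyphenyl)oxolan-3-yl]-N,N,N-trimethylmethanaminium iodide (not isolated) | C[N+](C)(C)C[C@@H]1C(=O)O[C@H](C)[C@H]1c1cc(OC)c(OC)c(OC)c1.[I-] | intermediate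
11 | (4S,5R)-5-methyl-3-methylidene-4-(3,4,5-trimethoxyphenyl)oxolan-2-one | C=C1C(=O)O[C@H](C)[C@H]1c1cc(OC)c(OC)c(OC)c1 | intermediate
12 | methyl 2-methoxyacetate | COCC(=O)OC | starting material
13 | methyl 2,4-dimethoxy-3-oxobutanoate (racemic) | COCC(=O)C(OC)C(=O)OC | intermediate
14 | 1,3-dimethoxypropan-2-one | COCC(=O)COC | intermediate
15 | 2-(1,3-dimethoxypropan-2-ylidene)-1,1-dimethylhydrazine | COCC(COC)=NN(C)C | intermediate
16 | lithium azaenolate of 15, N-lithio-N-(1,3-dimethoxyprop-1-en-2-yl)-N',N'-dimethylhydrazide (not isolated) | COC=C(COC)N([Li])N(C)C | intermediate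
17 | lithium (4S,5R)-3-[3-(2,2-dimethylhydrazinylidene)-2,4-dimethoxybutyl]-5-methyl-4-(3,4,5-trimethoxyphenyl)-4,5-dihydrofuran-2-olate (not isolated) | COCC(=NN(C)C)C(OC)CC1=C(O[Li])O[C@H](C)[C@H]1c1cc(OC)c(OC)c(OC)c1 | intermediate
18 | (3R,4S,5R)-3-[3-(2,2-dimethylhydrazinylidene)-2,4-dimethoxybutyl]-5-methyl-3-(prop-2-en-1-yl)-4-(3,4,5-trimethoxyphenyl)oxolan-2-one, both side-chain epimers | C=CC[C@]1(CC(OC)C(COC)=NN(C)C)C(=O)O[C@H](C)[C@H]1c1cc(OC)c(OC)c(OC)c1 | intermediate
19 | (6R)-3-(2,2-dimethylhydrazinylidene)-6-[(1S,2R)-2-hydroxy-1-(3,4,5-trimethoxyphenyl)propyl]-2,4-dimethoxy-6-(prop-2-en-1-yl)cyclohexan-1-one, epimers at C2 and C4 (not isolated) | C=CC[C@@]1(CC(OC)C(=NN(C)C)C(OC)C1=O)[C@H](c1cc(OC)c(OC)c(OC)c1)[C@@H](C)O | intermediate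
20 | (4R)-4-[(1S,2R)-2-hydroxy-1-(3,4,5-trimethoxyphenyl)propyl]-2,6-dimethoxy-4-(prop-2-en-1-yl)cyclohexane-1,3-dione, epimers at C2 and C6 (not isolated) | C=CC[C@@]1(CC(OC)C(=O)C(OC)C1=O)[C@H](c1cc(OC)c(OC)c(OC)c1)[C@@H](C)O | intermediate
21 | (2R,3S,3aR)-5,7-dimethoxy-2-methyl-3a-(prop-2-en-1-yl)-3-(3,4,5-trimethoxyphenyl)-3,3a,4,5-tetrahydro-1-benzofuran-6(2H)-one, both C5 epimers | C=CC[C@]12CC(OC)C(=O)C(OC)=C1O[C@H](C)[C@H]2c1cc(OC)c(OC)c(OC)c1 | intermediate
22 | lithium dienolate of 21, lithium (2R,3S,3aR)-5,7-dimethoxy-2-methyl-3a-(prop-2-en-1-yl)-3-(3,4,5-trimethoxyphenyl)-2,3,3a,4-tetrahydro-1-benzofuran-6-olate (not isolated) | C=CC[C@]12CC(OC)=C(O[Li])C(OC)=C1O[C@H](C)[C@H]2c1cc(OC)c(OC)c(OC)c1 | intermediate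
23 | (2R,3S,3aR,5S)-5,7-dimethoxy-2-methyl-3a-(prop-2-en-1-yl)-3-(3,4,5-trimethoxyphenyl)-3,3a,4,5-tetrahydro-1-benzofuran-6(2H)-one | C=CC[C@]12C[C@H](OC)C(=O)C(OC)=C1O[C@H](C)[C@H]2c1cc(OC)c(OC)c(OC)c1 | target

## Step count and risks

Total step count: 11. Longest linear sequence: 7 steps (1, 2, 4, 5, 9, 10, 11); the aryl branch (step 3) and the hydrazone branch (steps 6–8) run in parallel.

The three steps most likely to fail are steps 9, 10 and 11.

Step 9 can fail if the azaenolate deprotonates 11 at its benzylic position instead of adding, or if the lactone enolate is quenched before allylation. The fallback joins the fragments stepwise, setting out from 11 and 14. Ketone 14 is condensed with pyrrolidine to the enamine 1-(1,3-dimethoxyprop-1-en-2-yl)pyrrolidine F1. A Stork enamine Michael addition of F1 to 11 and aqueous hydrolysis give the keto lactone (3S,4R,5R)-3-(2,4-dimethoxy-3-oxobutyl)-5-methyl-4-(3,4,5-trimethoxyphenyl)oxolan-2-one F2. Condensation with Me2NNH2 gives the hydrazone lactone (3S,4R,5R)-3-[3-(2,2-dimethylhydrazinylidene)-2,4-dimethoxybutyl]-5-methyl-4-(3,4,5-trimethoxyphenyl)oxolan-2-one F3. LiN(iPr)2 then removes the lactone α-proton, now the most acidic one, and allyl bromide enters anti to the aryl group, which comes back to the route at 18.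

Step 10 can fail if the azaenolate is too slow to attack the hindered, α-quaternary lactone carbonyl or if the β-keto hydrazone resists hydrolysis. The fallback sets out from 18 and swaps the nucleophile for the free ketone enolate under reversible conditions. The hydrazone is cleaved first with CuCl2·2H2O in aqueous THF to the keto lactone (3R,4S,5R)-3-(2,4-dimethoxy-3-oxobutyl)-5-methyl-3-(prop-2-en-1-yl)-4-(3,4,5-trimethoxyphenyl)oxolan-2-one F4. KOtBu in THF then effects a thermodynamic Dieckmann-type closure, driven by formation of the stabilised dione enolate. This comes back to the route at 20, which TsOH in warm toluene closes to 21.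

Step 11 can fail if kinetic protonation is not face-selective; the 5S epimer carries a pseudo-axial methoxy group and is probably not the thermodynamic one, so it cannot be reached by simple equilibration and the work-up must stay neutral. The fallback sets out from 21 and gives up kinetic control in favour of separation with recycling. Chromatography of 21 gives 23 directly together with the epimer (2R,3S,3aR,5R)-5,7-dimethoxy-2-methyl-3a-(prop-2-en-1-yl)-3-(3,4,5-trimethoxyphenyl)-3,3a,4,5-tetrahydro-1-benzofuran-6(2H)-one F5. F5 is re-equilibrated with DBU in MeOH, which comes back to the route at 21, and the mixture is separated again until the material is drained into 23.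

## Further compounds

F1 | step 9 | 1-(1,3-dimethoxyprop-1-en-2-yl)pyrrolidine | COC=C(COC)N1CCCC1
F2 | step 9 | (3S,4R,5R)-3-(2,4-dimethoxy-3-oxobutyl)-5-methyl-4-(3,4,5-trimethoxyphenyl)oxolan-2-one | COCC(=O)C(OC)C[C@@H]1C(=O)O[C@H](C)[C@H]1c1cc(OC)c(OC)c(OC)c1
F3 | step 9 | (3S,4R,5R)-3-[3-(2,2-dimethylhydrazinylidene)-2,4-dimethoxybutyl]-5-methyl-4-(3,4,5-trimethoxyphenyl)oxolan-2-one | COCC(=NN(C)C)C(OC)C[C@@H]1C(=O)O[C@H](C)[C@H]1c1cc(OC)c(OC)c(OC)c1
F4 | step 10 | (3R,4S,5R)-3-(2,4-dimethoxy-3-oxobutyl)-5-methyl-3-(prop-2-en-1-yl)-4-(3,4,5-trimethoxyphenyl)oxolan-2-one | C=CC[C@]1(CC(OC)C(=O)COC)C(=O)O[C@H](C)[C@H]1c1cc(OC)c(OC)c(OC)c1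
F5 | step 11 | (2R,3S,3aR,5R)-5,7-dimethoxy-2-methyl-3a-(prop-2-en-1-yl)-3-(3,4,5-trimethoxyphenyl)-3,3a,4,5-tetrahydro-1-benzofuran-6(2H)-one | C=CC[C@]12C[C@@H](OC)C(=O)C(OC)=C1O[C@H](C)[C@H]2c1cc(OC)c(OC)c(OC)c1
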